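**Plan**

- Retrosynthetic cuts, in order: C9–C11 (sp2–sp3 coupling of a C9 enol triflate with the complete C11–C16 chain); C4–CH3 and C5–H (reductive methylation of a C4=C5 unsaturated ester); ring A at C1=C2 and C4=C5 at once ([3+3] double carbonyl olefination); C10–C1.
- Forward: ring B is bought as 2-methylcyclohexane-1,3-dione. Ring A is closed onto it in one flask (Wittig at C1, Horner–Wadsworth–Emmons at C5) by a C2–C3–C4(C19) ylide/phosphonate. The side chain is joined last.
- Feature that allows this: in ring A, C1 and C5 both hang on the quaternary C10 of the ring A/ring B junction. Ring B can therefore carry a formyl group (C1) and a ring ketone (C5) that cannot enolise through C10 and that differ enough in reactivity to be taken in order.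
- Stereochemistry: C10 from yeast desymmetrisation of the prochiral dione; C5 (trans fusion) and C4 from Li/NH3 reduction–methylation steered by the C10 methyl; C13=C14 (E) from a syn-carbocupration; the C8=C9 position from the enol triflate.

Key step: step 8

Remark: labdane numbering is used for positions (ring A = C1–C5 and C10; ring B = C5–C10; C19 = ester/CH2O carbon on C4; C20 = methyl on C10). The methylation of step 12 is assumed to give C8 epimers, which converge in step 13.

Step 1
Reactants: 1 2-methylcyclohexane-1,3-dione; 2 3-bromoprop-1-ene (allyl bromide)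
Product: 3 2-methyl-2-(prop-2-en-1-yl)cyclohexane-1,3-dione
Conditions: NaOH (1 M aq), 20 °C
Reagents that add atoms: none
Why: C-allylation (SN2) of the doubly stabilised enolate in water, where solvation of the enolate oxygens favours attack through carbon, should give the prochiral 2,2-disubstituted dione; no stereocentre is formed.

Step 2
Reactants: 3 2-methyl-2-(prop-2-en-1-yl)cyclohexane-1,3-dione
Product: 4 (2S,3S)-3-hydroxy-2-methyl-2-(prop-2-en-1-yl)cyclohexan-1-one
Conditions: baker's yeast (Saccharomyces cerevisiae), sucrose, H2O, 30 °C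
Reagents that add atoms: none
Why: enzymatic desymmetrising carbonyl reduction, a known reaction of 2,2-disubstituted cyclohexane-1,3-diones in which the yeast reductases take one of the two enantiotopic carbonyl groups from one face, should give the (2S,3S) ketol and so fix the quaternary carbon that becomes C10 (carbinol carbon = future C5, remaining ketone = future C9).

Step 3
Reactants: 4 (2S,3S)-3-hydroxy-2-methyl-2-(prop-2-en-1-yl)cyclohexan-1-one
Product: 5 (6S,7S)-6-methyl-6-(prop-2-en-1-yl)-1,4-dioxaspiro[4.5]decan-7-ol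
Conditions: ethane-1,2-diol, p-TsOH (cat.), benzene, reflux with azeotropic removal of water
Reagents that add atoms: ethane-1,2-diol, OCCO
Why: acid-catalysed ketalisation masks the remaining ketone (future C9) as a dioxolane and leaves both stereocentres untouched.

Step 4
Reactants: 5 (6S,7S)-6-methyl-6-(prop-2-en-1-yl)-1,4-dioxaspiro[4.5]decan-7-ol
Product: 6 (6S)-6-methyl-6-(prop-2-en-1-yl)-1,4-dioxaspiro[4.5]decan-7-one
Conditions: Pr4N[RuO4] (cat.), N-methylmorpholine N-oxide, 4 Å molecular sieves, CH2Cl2, 20 °C
Reagents that add atoms: none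
Why: Ley–Griffith oxidation of the secondary alcohol gives the future C5 ketone under non-acidic conditions that spare the dioxolane; the quaternary centre has no α-hydrogen and cannot epimerise.

Step 5
Reactants: 6 (6S)-6-methyl-6-(prop-2-en-1-yl)-1,4-dioxaspiro[4.5]decan-7-one
Product: 7 (6S)-6-methyl-6-[(1E)-prop-1-en-1-yl]-1,4-dioxaspiro[4.5]decan-7-one
Conditions: RuHCl(CO)(PPh3)3 (cat.), toluene, 80 °C
Reagents that add atoms: none
Why: ruthenium hydride-catalysed alkene isomerisation (hydrometalation/β-hydride elimination) moves the terminal double bond one position to the more stable internal E-alkene and stops there because the next carbon is quaternary.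

Step 6
Reactants: 7 (6S)-6-methyl-6-[(1E)-prop-1-en-1-yl]-1,4-dioxaspiro[4.5]decan-7-one
Product: 9 (6S)-6-methyl-7-oxo-1,4-dioxaspiro[4.5]decane-6-carbaldehyde, via ozonide 8 (not isolated)
Conditions: O3, CH2Cl2, −78 °C; then PPh3, −78 → 20 °C
Reagents that add atoms: ozone, [O-][O+]=O
Why: ozonolysis (cycloaddition, cycloreversion and recombination to the ozonide, then reduction by the phosphine) cuts the propenyl group down to the C1 aldehyde; the quaternary centre carries no α-hydrogen and keeps its configuration.

Step 7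
Reactants: 10 trimethyl phosphonoacetate; 11 ethenyl(triphenyl)phosphonium bromide
Product: 12 [3-(dimethoxyphosphoryl)-4-methoxy-4-oxobutyl](triphenyl)phosphonium bromide (racemic)
Conditions: 10 (3 equiv), DBU (cat.), MeCN, 20 °C; precipitation with Et2O
Reagents that add atoms: none
Why: conjugate addition of the phosphonoacetate carbanion to the vinylphosphonium salt; the ylide first formed is protonated by a further molecule of 10, so the base turns over, and the excess of 10 holds back a second addition.

Step 8
Reactants: 9 (6S)-6-methyl-7-oxo-1,4-dioxaspiro[4.5]decane-6-carbaldehyde; 12 [3-(dimethoxyphosphoryl)-4-methoxy-4-oxobutyl](triphenyl)phosphonium bromide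
Product: 15 methyl (4'aS)-4'a-methyl-4'a,6',7',8'-tetrahydro-2'H-spiro[1,3-dioxolane-2,5'-naphthalene]-1'-carboxylate (ring A 1,4-diene with C1=C2 and C4=C5; C9 dioxolane), via ylide phosphonate dianion 13 (not isolated), via Z-alkenyl phosphonate anion 14 (not isolated)
Conditions: 12, KN(SiMe3)2 (2.05 equiv), THF, −78 → 0 °C; then 9, −78 → 20 °C; then 60 °C
Reagents that add atoms: none
Why: Two equivalents of base turn 12 into the ylide/phosphonate dianion 13; its non-stabilised ylide carbon (C2) adds at −78 °C to the only aldehyde of 9 (C1) and the oxaphosphetane collapses to the Z-alkene 14, after which the phosphonoacetate carbanion (C4), too stabilised and too hindered to have competed for the neopentyl aldehyde, adds to the ring ketone (C5) and loses dimethyl phosphate in an intramolecular Horner–Wadsworth–Emmons reaction. The closest known reaction types are the Wittig olefination of α-quaternary aldehydes, the ring-closing Horner–Wadsworth–Emmons reaction of keto phosphonoacetates to cycloalkene carboxylates and the double Wittig cyclo-olefination of dicarbonyl compounds with bis-ylides. Ring A is closed in the second olefination by a 6-exo-trig addition of C4 to the C5 carbonyl group, which only the cis C1=C2 alkene can reach. No new stereocentre is formed, and C10 is preserved because neither carbonyl group can enolise through the quaternary carbon. The step needs regioselectivity (C2 to C1 and C4 to C5, not the reverse), secured by pairing the more reactive nucleophile with the more reactive carbonyl group at low temperature, and Z selectivity in the Wittig stage, secured by the salt-free potassium base; any E-alkene cannot cyclise and should remain as a separable open-chain by-product.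

Step 9
Reactants: 15 methyl (4'aS)-4'a-methyl-4'a,6',7',8'-tetrahydro-2'H-spiro[1,3-dioxolane-2,5'-naphthalene]-1'-carboxylate
Product: 16 methyl (4'aS)-4'a-methyl-3',4',4'a,6',7',8'-hexahydro-2'H-spiro[1,3-dioxolane-2,5'-naphthalene]-1'-carboxylate (C4=C5 ester only)
Conditions: H2 (1 atm), RhCl(PPh3)3 (cat.), benzene/EtOH, 20 °C
Reagents that add atoms: none
Why: homogeneous catalytic hydrogenation with this rhodium complex is very sensitive to alkene substitution, so the cis-disubstituted C1=C2 bond should be reduced and the tetrasubstituted, ester-conjugated C4=C5 bond left.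

Step 10
Reactants: 16 methyl (4'aS)-4'a-methyl-3',4',4'a,6',7',8'-hexahydro-2'H-spiro[1,3-dioxolane-2,5'-naphthalene]-1'-carboxylate
Product: 18 methyl (1'S,4'aS,8'aR)-1',4'a-dimethyloctahydro-1'H-spiro[1,3-dioxolane-2,5'-naphthalene]-1'-carboxylate (trans-decalin; 4β-CO2Me axial, 4α-CH3, 5α-H, 10β-CH3), via lithium ester enolate 17 (not isolated)
Conditions: Li, NH3(l)/THF, t-BuOH (1 equiv), −78 °C; isoprene; then MeI, −78 → −33 °C
Reagents that add atoms: iodomethane, CI
Why: dissolving-metal reductive alkylation of the α,β-unsaturated ester: two-electron reduction and axial protonation of the β-carbon (C5) from the α-face should give the trans-fused enolate 17, and MeI should then approach the exocyclic enolate from the equatorial α-face away from the axial C10 methyl, which places CH3 α and CO2Me β (axial) at C4.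

Step 11
Reactants: 18 methyl (1'S,4'aS,8'aR)-1',4'a-dimethyloctahydro-1'H-spiro[1,3-dioxolane-2,5'-naphthalene]-1'-carboxylate
Product: 19 methyl (1S,4aS,8aR)-1,4a-dimethyl-5-oxodecahydronaphthalene-1-carboxylate (C9 ketone)
Conditions: HCl (2 M aq), THF, 40 °C
Reagents that add atoms: water, O
Why: acid-catalysed ketal hydrolysis frees the C9 ketone; C5 is not α to a carbonyl group and C4 and C10 are quaternary, so no stereocentre can epimerise.

Step 12
Reactants: 19 methyl (1S,4aS,8aR)-1,4a-dimethyl-5-oxodecahydronaphthalene-1-carboxylate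
Product: 21 methyl (1S,4aS,8aR)-1,4a,6-trimethyl-5-oxodecahydronaphthalene-1-carboxylate (8-methyl ketone, C8 epimers), via lithium enolate 20 (not isolated)
Conditions: LiN(i-Pr)2, THF, −78 °C; then MeI, −78 → 0 °C
Reagents that add atoms: iodomethane, CI
Why: kinetic enolate alkylation: the base can deprotonate only C8 (C10 is quaternary and the ester has no α-hydrogen), and methylation there gives an epimer mixture of no consequence because C8 becomes trigonal in the next step.

Step 13
Reactants: 21 methyl (1S,4aS,8aR)-1,4a,6-trimethyl-5-oxodecahydronaphthalene-1-carboxylate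
Product: 23 methyl (1S,4aS,8aR)-1,4a,6-trimethyl-5-[(trifluoromethanesulfonyl)oxy]-1,2,3,4,4a,7,8,8a-octahydronaphthalene-1-carboxylate, via potassium enolate 22 (not isolated)
Conditions: KN(SiMe3)2, THF, −78 → 0 °C; then PhNTf2, 0 °C
Reagents that add atoms: N-phenylbis(trifluoromethanesulfonimide), O=S(=O)(N(c1ccccc1)S(=O)(=O)C(F)(F)F)C(F)(F)F
Why: removal of the last C8 hydrogen gives the tetrasubstituted enolate and O-sulfonylation traps it as the enol triflate, which fixes the double bond at C8=C9.

Step 14
Reactants: 23 methyl (1S,4aS,8aR)-1,4a,6-trimethyl-5-[(trifluoromethanesulfonyl)oxy]-1,2,3,4,4a,7,8,8a-octahydronaphthalene-1-carboxylate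
Product: 24 (4aS,5S,8aS)-5-(hydroxymethyl)-2,5,8a-trimethyl-3,4,4a,5,6,7,8,8a-octahydronaphthalen-1-yl trifluoromethanesulfonate
Conditions: i-Bu2AlH, CH2Cl2, −78 → 0 °C; aqueous potassium sodium tartrate work-up
Reagents that add atoms: none
Why: hydride reduction of the neopentyl methyl ester to the primary alcohol (C19) by the aluminium hydride, which at low temperature should not attack the enol triflate.

Step 15
Reactants: 24 (4aS,5S,8aS)-5-(hydroxymethyl)-2,5,8a-trimethyl-3,4,4a,5,6,7,8,8a-octahydronaphthalen-1-yl trifluoromethanesulfonate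
Product: 25 [(1S,4aS,8aS)-1,4a,6-trimethyl-5-[(trifluoromethanesulfonyl)oxy]-1,2,3,4,4a,7,8,8a-octahydronaphthalen-1-yl]methyl acetate
Conditions: Ac2O, pyridine, DMAP (cat.), CH2Cl2, 20 °C
Reagents that add atoms: acetic anhydride, CC(=O)OC(C)=O
Why: DMAP-catalysed acylation of the primary alcohol installs the C19 acetate.

Step 16
Reactants: 26 methyl but-2-ynoate; 27 ethenylmagnesium bromide (vinylmagnesium bromide)
Product: 29 methyl (2E)-3-methylpenta-2,4-dienoate, via alkenylcopper 28 (not isolated)
Conditions: 27, CuBr·SMe2, THF, −78 °C; then 26, −78 °C; then MeOH, −78 °C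
Reagents that add atoms: none
Why: syn-carbocupration of the ynoate by vinylcopper gives the alkenylcopper with vinyl and copper cis, and protonation with retention at low temperature should give the 2E-dienoate, which carries the C13=C14 geometry of the target.

Step 17
Reactants: 25 [(1S,4aS,8aS)-1,4a,6-trimethyl-5-[(trifluoromethanesulfonyl)oxy]-1,2,3,4,4a,7,8,8a-octahydronaphthalen-1-yl]methyl acetate; 29 methyl (2E)-3-methylpenta-2,4-dienoate
Product: 31 methyl 19-acetoxylabda-8,13E-dien-15-oate (4S,5R,10S), via alkylborane 30 (not isolated)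
Conditions: 29, 9-BBN, THF, 0 → 20 °C; then 25, Pd(dppf)Cl2 (cat.), K3PO4 (aq), DMF, 20 → 50 °C
Reagents that add atoms: none
Why: anti-Markovnikov hydroboration of the terminal vinyl group gives the primary alkylborane (the trisubstituted, ester-conjugated alkene is inert), and B-alkyl Suzuki–Miyaura coupling with the enol triflate (oxidative addition to zerovalent palladium, base-assisted transmetalation, reductive elimination) forms C9–C11 with both double bond geometries and all stereocentres unchanged.

**Compound list**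

1 | 2-methylcyclohexane-1,3-dione | CC1C(=O)CCCC1=O | starting material
2 | 3-bromoprop-1-ene (allyl bromide) | C=CCBr | starting material
3 | 2-methyl-2-(prop-2-en-1-yl)cyclohexane-1,3-dione | C=CCC1(C)C(=O)CCCC1=O | intermediate
4 | (2S,3S)-3-hydroxy-2-methyl-2-(prop-2-en-1-yl)cyclohexan-1-one | C=CC[C@]1(C)C(=O)CCC[C@@H]1O | intermediate
5 | (6S,7S)-6-methyl-6-(prop-2-en-1-yl)-1,4-dioxaspiro[4.5]decan-7-ol | C=CC[C@]1(C)C2(OCCO2)CCC[C@@H]1O | intermediate
6 | (6S)-6-methyl-6-(prop-2-en-1-yl)-1,4-dioxaspiro[4.5]decan-7-one | C=CC[C@]1(C)C2(OCCO2)CCCC1=O | intermediate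
7 | (6S)-6-methyl-6-[(1E)-prop-1-en-1-yl]-1,4-dioxaspiro[4.5]decan-7-one | C/C=C/[C@]1(C)C2(OCCO2)CCCC1=O | intermediate
8 | (6S)-6-methyl-6-(5-methyl-1,2,4-trioxolan-3-yl)-1,4-dioxaspiro[4.5]decan-7-one (ozonide, trioxolane epimers) | CC1OC(OO1)[C@]2(C)C3(OCCO3)CCCC2=O | intermediate
9 | (6S)-6-methyl-7-oxo-1,4-dioxaspiro[4.5]decane-6-carbaldehyde | O=C[C@]1(C)C2(OCCO2)CCCC1=O | intermediate
10 | trimethyl phosphonoacetate | COC(=O)CP(=O)(OC)OC | starting material
11 | ethenyl(triphenyl)phosphonium bromide | C=C[P+](c1ccccc1)(c1ccccc1)c1ccccc1.[Br-] | starting material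
12 | [3-(dimethoxyphosphoryl)-4-methoxy-4-oxobutyl](triphenyl)phosphonium bromide (racemic) | COC(=O)C(CC[P+](c1ccccc1)(c1ccccc1)c1ccccc1)P(=O)(OC)OC.[Br-] | intermediate
13 | potassium salt of the ylide/phosphonate dianion of 12 | COC(=O)[C-](C[CH-][P+](c1ccccc1)(c1ccccc1)c1ccccc1)P(=O)(OC)OC.[K+] | intermediate
14 | potassium salt of the C2 carbanion of methyl (4Z)-2-(dimethoxyphosphoryl)-5-[(6S)-6-methyl-7-oxo-1,4-dioxaspiro[4.5]decan-6-yl]pent-4-enoate | COC(=O)[C-](C/C=C\[C@]1(C)C2(OCCO2)CCCC1=O)P(=O)(OC)OC.[K+] | intermediate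
15 | methyl (4'aS)-4'a-methyl-4'a,6',7',8'-tetrahydro-2'H-spiro[1,3-dioxolane-2,5'-naphthalene]-1'-carboxylate | COC(=O)C1=C2CCCC3(OCCO3)[C@@]2(C)C=CC1 | intermediate
16 | methyl (4'aS)-4'a-methyl-3',4',4'a,6',7',8'-hexahydro-2'H-spiro[1,3-dioxolane-2,5'-naphthalene]-1'-carboxylate | COC(=O)C1=C2CCCC3(OCCO3)[C@@]2(C)CCC1 | intermediate
17 | lithium ester enolate formed from 16 (trans-fused, 5α-H) | C12(OCCO1)CCC[C@H]3C(=C(OC)[O-])CCC[C@]23C.[Li+] | intermediate
18 | methyl (1'S,4'aS,8'aR)-1',4'a-dimethyloctahydro-1'H-spiro[1,3-dioxolane-2,5'-naphthalene]-1'-carboxylate | C12(OCCO1)CCC[C@H]3[C@@](C)(C(=O)OC)CCC[C@]23C | intermediate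
19 | methyl (1S,4aS,8aR)-1,4a-dimethyl-5-oxodecahydronaphthalene-1-carboxylate | O=C1CCC[C@H]2[C@@](C)(C(=O)OC)CCC[C@]12C | intermediate
20 | lithium enolate of 19 (C8=C9) | [O-]C1=CCC[C@H]2[C@@](C)(C(=O)OC)CCC[C@]12C.[Li+] | intermediate
21 | methyl (1S,4aS,8aR)-1,4a,6-trimethyl-5-oxodecahydronaphthalene-1-carboxylate (C6 epimers, C8 in labdane numbering) | O=C1C(C)CC[C@H]2[C@@](C)(C(=O)OC)CCC[C@]12C | intermediate
22 | potassium enolate of 21 (C8=C9) | [O-]C1=C(C)CC[C@H]2[C@@](C)(C(=O)OC)CCC[C@]12C.[K+] | intermediate
23 | methyl (1S,4aS,8aR)-1,4a,6-trimethyl-5-[(trifluoromethanesulfonyl)oxy]-1,2,3,4,4a,7,8,8a-octahydronaphthalene-1-carboxylate | O=S(=O)(OC1=C(C)CC[C@H]2[C@@](C)(C(=O)OC)CCC[C@]12C)C(F)(F)F | intermediate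
24 | (4aS,5S,8aS)-5-(hydroxymethyl)-2,5,8a-trimethyl-3,4,4a,5,6,7,8,8a-octahydronaphthalen-1-yl trifluoromethanesulfonate | O=S(=O)(OC1=C(C)CC[C@H]2[C@@](C)(CO)CCC[C@]12C)C(F)(F)F | intermediate
25 | [(1S,4aS,8aS)-1,4a,6-trimethyl-5-[(trifluoromethanesulfonyl)oxy]-1,2,3,4,4a,7,8,8a-octahydronaphthalen-1-yl]methyl acetate | O=S(=O)(OC1=C(C)CC[C@H]2[C@@](C)(COC(C)=O)CCC[C@]12C)C(F)(F)F | intermediate
26 | methyl but-2-ynoate | CC#CC(=O)OC | starting material
27 | ethenylmagnesium bromide (vinylmagnesium bromide) | C=C[Mg]Br | starting material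
28 | methyl (2Z)-2-cuprio-3-methylpenta-2,4-dienoate (alkenylcopper, vinyl and copper cis) | COC(=O)/C([Cu])=C(\C)C=C | intermediate
29 | methyl (2E)-3-methylpenta-2,4-dienoate | COC(=O)/C=C(\C)C=C | intermediate
30 | methyl (2E)-5-(9-borabicyclo[3.3.1]nonan-9-yl)-3-methylpent-2-enoate | COC(=O)/C=C(\C)CCB1C2CCCC1CCC2 | intermediate
31 | methyl 19-acetoxylabda-8,13E-dien-15-oate = methyl (2E)-5-[(4aR,5S,8aS)-5-(acetoxymethyl)-2,5,8a-trimethyl-3,4,4a,5,6,7,8,8a-octahydronaphthalen-1-yl]-3-methylpent-2-enoate | COC(=O)/C=C(\C)CCC1=C(C)CC[C@H]2[C@@](C)(COC(C)=O)CCC[C@]12C | target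

**Step count**

Total: 17 steps (steps 7 and 16 prepare the two side fragments). Longest linear sequence: 15 steps (1–6, 8–15, 17).

**Steps most likely to fail, with fallbacks**

Step 8. What may go wrong: erosion of Z selectivity in the Wittig stage, which leaves an E-alkene that cannot reach the ketone, or failure of the phosphonate carbanion to add to the hindered ketone next to the quaternary carbon. The fallback sets out from 9 and returns at 15. It closes ring A by olefin metathesis instead of by the second carbonyl olefination. Methylenation of the aldehyde of 9 (Ph3PCH3Br, KN(SiMe3)2, THF, −78 °C; the aldehyde should react before the ketone) should give (6S)-6-ethenyl-6-methyl-1,4-dioxaspiro[4.5]decan-7-one F1. Aldol addition of the enolate of methyl pent-4-enoate (LiN(i-Pr)2, then CeCl3, THF, −78 °C) to the ketone should give methyl 2-[(6S)-6-ethenyl-7-hydroxy-6-methyl-1,4-dioxaspiro[4.5]decan-7-yl]pent-4-enoate F2, a diastereomer mixture at two centres that are both removed later. Ring-closing metathesis of the two vinyl groups (second-generation Grubbs catalyst, CH2Cl2, 40 °C) should give methyl (4'aS)-8'a-hydroxy-4'a-methyl-2',4'a,6',7',8',8'a-hexahydro-1'H-spiro[1,3-dioxolane-2,5'-naphthalene]-1'-carboxylate F3. Dehydration (SOCl2, pyridine, 0 °C, then DBU to bring any β,γ-isomer into conjugation with the ester) should give 15.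

Step 10. What may go wrong: over-reduction of the ester group in liquid ammonia, or poor facial selectivity when the enolate is trapped in the reducing medium. The fallback sets out from 16 and returns at 18. It separates reduction from alkylation. Conjugate reduction of 16 with magnesium in methanol (20 °C) should give methyl (4'aS)-4'a-methyloctahydro-1'H-spiro[1,3-dioxolane-2,5'-naphthalene]-1'-carboxylate F4, with the trans ring fusion set by protonation of the β-carbanion and C4 epimers of no consequence. Deprotonation with LiN(i-Pr)2 (THF, −78 °C) and addition of MeI should then methylate the ester enolate from the equatorial α-face to give 18.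

Step 17. What may go wrong: slow oxidative addition and transmetalation at the hindered tetrasubstituted triflate, or hydroboration of 29 at the wrong position. The fallback sets out from 25 and returns at 31. It builds the chain in stages through an sp2–sp2 coupling. A Heck reaction of 25 with but-3-en-2-one (Pd(OAc)2, PPh3, Et3N, DMF, 80 °C) should give [(1S,4aS,8aR)-1,4a,6-trimethyl-5-[(1E)-3-oxobut-1-en-1-yl]-1,2,3,4,4a,7,8,8a-octahydronaphthalen-1-yl]methyl acetate F5. Chemoselective 1,4-reduction of the disubstituted enone double bond (Ph2SiH2, ZnCl2, Pd(PPh3)4, CHCl3, 20 °C) should give [(1S,4aS,8aR)-1,4a,6-trimethyl-5-(3-oxobutyl)-1,2,3,4,4a,7,8,8a-octahydronaphthalen-1-yl]methyl acetate F6. Horner–Wadsworth–Emmons olefination of the methyl ketone with 10 (NaH, THF, 0 → 20 °C) should give 31; the E isomer is expected to predominate and the Z isomer would be removed by chromatography.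

Further compounds
F1 | step 8 | (6S)-6-ethenyl-6-methyl-1,4-dioxaspiro[4.5]decan-7-one | C=C[C@]1(C)C2(OCCO2)CCCC1=O
F2 | step 8 | methyl 2-[(6S)-6-ethenyl-7-hydroxy-6-methyl-1,4-dioxaspiro[4.5]decan-7-yl]pent-4-enoate | C=CCC(C(=O)OC)C1(O)CCCC2(OCCO2)[C@@]1(C)C=C
F3 | step 8 | methyl (4'aS)-8'a-hydroxy-4'a-methyl-2',4'a,6',7',8',8'a-hexahydro-1'H-spiro[1,3-dioxolane-2,5'-naphthalene]-1'-carboxylate | COC(=O)C1CC=C[C@]2(C)C3(OCCO3)CCCC12O
F4 | step 10 | methyl (4'aS)-4'a-methyloctahydro-1'H-spiro[1,3-dioxolane-2,5'-naphthalene]-1'-carboxylate (trans ring fusion) | C12(OCCO1)CCC[C@H]3C(C(=O)OC)CCC[C@]23C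
F5 | step 17 | [(1S,4aS,8aR)-1,4a,6-trimethyl-5-[(1E)-3-oxobut-1-en-1-yl]-1,2,3,4,4a,7,8,8a-octahydronaphthalen-1-yl]methyl acetate | CC(=O)/C=C/C1=C(C)CC[C@H]2[C@@](C)(COC(C)=O)CCC[C@]12C
F6 | step 17 | [(1S,4aS,8aR)-1,4a,6-trimethyl-5-(3-oxobutyl)-1,2,3,4,4a,7,8,8a-octahydronaphthalen-1-yl]methyl acetate | CC(=O)CCC1=C(C)CC[C@H]2[C@@](C)(COC(C)=O)CCC[C@]12C
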